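**Plan**
Locants: C1 carries the exocyclic CH2 (C8), C2 and C3 are CH2, C4 carries Br, C5 is CMe2, C6 carries the arylmethyl carbon C7.
Retrosynthesis: the hydroquinone goes back to its dimethyl ether. C1=C8 goes back to a C1=C2 cyclohexenylmethanol (allylic diazene shift). C4–Br is then cut and C2–C4 re-joined, and last the cyclopropane CH2 (C3), C1–C8 and C6–C7 are cut.
Enabling feature: Br–C4 is homoallylic to C1 along C4–C3–C2–C1. The six-membered ring is therefore the opened form of a bicyclo[3.1.0]hexane: cyclopentane C1–C2–C4–C5–C6 fused to cyclopropane C2–C3–C4, with a leaving group on C1.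
Forward order: arylmethyl bromide, then C6–C7 alkylation of 4,4-dimethylcyclopentenone, C8 added to C1, cyclopropane on C2=C4, ring enlargement five to six by bromide, alkene transposition, release of the hydroquinone.
Stereochemistry: C6 comes from the SAMP auxiliary. The C1–OH is set by addition anti to C7, and the cyclopropane by OH-directed CH2 delivery. C4 arises by inversion at the cyclopropane carbon, which gives cis-1,3 Br/CH2Ar.

Key step: step 8

Remark on the chemistry: the C=N geometry of hydrazones 5 and 7 is left open. It is lost on cleavage and has no bearing on the route.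

**Step 1**
Reactants: 1 2-bromo-1,4-dimethoxybenzene
Product: 2 1-bromo-4-(bromomethyl)-2,5-dimethoxybenzene
Conditions: (CH2O)n, 33% HBr in AcOH, AcOH, 50 °C
Reagents that add atoms: formaldehyde (as paraformaldehyde) C=O; hydrogen bromide Br
Why: Blanc-type bromomethylation, in which the free position para to Br and ortho to a methoxy group is the most activated and least hindered, so the 1,2,4,5-pattern of the target arene should result.

**Step 2**
Reactants: 3 4,4-dimethylcyclopent-2-en-1-one; 4 (S)-1-amino-2-(methoxymethyl)pyrrolidine (SAMP)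
Product: 5 SAMP hydrazone of 3
Conditions: cat. TsOH·H2O, cyclohexane, reflux, Dean–Stark trap
Reagents that add atoms: none
Why: Acid-catalysed hydrazone condensation, in which conjugate addition of the hydrazine is held back by the quaternary carbon next to the enone β-carbon and the auxiliary brings in the only external source of chirality.

**Step 3**
Reactants: 5 SAMP hydrazone of 3; 2 1-bromo-4-(bromomethyl)-2,5-dimethoxybenzene
Product: 7 (5R)-5-(4-bromo-2,5-dimethoxybenzyl) SAMP hydrazone, via lithium azaenolate 6 (not isolated)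
Conditions: LiN(iPr)2, THF, 0 °C; then 2, −95 to −20 °C
Reagents that add atoms: none
Why: Enders SAMP hydrazone alkylation, in which only the α' CH2 (C6) can be deprotonated because C5 is quaternary, and the lithium-chelated azaenolate should take up the benzylic bromide on the face left open by the methoxymethylpyrrolidine, which for SAMP corresponds to (R) at C6.

**Step 4**
Reactants: 7 (5R)-5-(4-bromo-2,5-dimethoxybenzyl) SAMP hydrazone
Product: 8 (R)-5-(4-bromo-2,5-dimethoxybenzyl)-4,4-dimethylcyclopent-2-en-1-one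
Conditions: sat. aq (CO2H)2, Et2O, rt
Reagents that add atoms: water O
Why: Two-phase hydrazone hydrolysis with oxalic acid, a mild way to free α-substituted ketones without epimerisation that spares the alkene and lets the auxiliary be recovered.

**Step 5**
Reactants: 8 (R)-5-(4-bromo-2,5-dimethoxybenzyl)-4,4-dimethylcyclopent-2-en-1-one
Product: 10 (1S,5R)-5-(4-bromo-2,5-dimethoxybenzyl)-1-(hydroxymethyl)-4,4-dimethylcyclopent-2-en-1-ol, via beta-hydroxysilane 9 (not isolated)
Conditions: (iPrO)Me2SiCH2MgCl, LaCl3·2LiCl (30 mol %), THF, −20 to 0 °C; aq NH4Cl; crude 9 then 30% H2O2, KF, KHCO3, THF/MeOH, rt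
Reagents that add atoms: [(isopropoxydimethylsilyl)methyl]magnesium chloride CC(C)O[Si](C)(C)C[Mg]Cl; hydrogen peroxide OO
Why: Nucleophilic hydroxymethylation (silylmethyl Grignard 1,2-addition, then Tamao oxidation), in which the reagent should reach C1 on the face anti to the neighbouring arylmethyl group so that the tertiary OH ends up cis to it, while 1,4-addition is blocked by the neopentyl β-carbon.

**Step 6**
Reactants: 10 (1S,5R)-5-(4-bromo-2,5-dimethoxybenzyl)-1-(hydroxymethyl)-4,4-dimethylcyclopent-2-en-1-ol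
Product: 11 primary triethylsilyl ether of 10
Conditions: Et3SiCl (1.05 equiv), imidazole, CH2Cl2, −20 °C
Reagents that add atoms: chlorotriethylsilane CC[Si](Cl)(CC)CC
Why: Selective silylation of the primary over the tertiary alcohol on steric grounds, which removes the competing directing group on the lower face and shields that face.

**Step 7**
Reactants: 11 primary triethylsilyl ether of 10
Product: 12 (1S,2S,3R,5R)-3-(4-bromo-2,5-dimethoxybenzyl)-4,4-dimethyl-2-{[(triethylsilyl)oxy]methyl}bicyclo[3.1.0]hexan-2-ol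
Conditions: Et2Zn, CH2I2, CH2Cl2, −10 °C to rt
Reagents that add atoms: diiodomethane ICI
Why: Hydroxyl-directed Simmons–Smith cyclopropanation (Furukawa variant), in which the zinc alkoxide at C1 should deliver CH2 (C3) to the C2=C4 alkene on its own face and so set C2 and C4 with the cyclopropane cis to the OH and to the arylmethyl group.

**Step 8**
Reactants: 12 (1S,2S,3R,5R)-3-(4-bromo-2,5-dimethoxybenzyl)-4,4-dimethyl-2-{[(triethylsilyl)oxy]methyl}bicyclo[3.1.0]hexan-2-ol
Product: 15 [(4R,6S)-4-bromo-6-(4-bromo-2,5-dimethoxybenzyl)-5,5-dimethylcyclohex-1-en-1-yl]methanol, via cyclopropyl diol 13 (not isolated), via cyclopropylcarbinyl cation 14 (not isolated)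
Conditions: 48% aq HBr (2 equiv), LiBr (5 equiv), Et2O, −10 to 0 °C; aq NaHCO3
Reagents that add atoms: hydrogen bromide Br
Why: Acid strips the silyl ether and ionises the tertiary C1–OH to the cyclopropylcarbinyl cation 14, whose charge is shared with C4 through the C2–C4 bond; bromide attacks C4 anti to that bond, C2–C4 breaks, C1=C2 forms, and the cyclopentane C1–C2–C4–C5–C6 becomes the cyclohexene C1–C6 with release of the cyclopropane strain. The closest known reaction types are the Julia cyclopropylcarbinol to homoallyl bromide rearrangement, the 3,5-cyclosteroid to 3β-halo-5-ene opening and the acid-induced thujane to p-menthane ring enlargement, all on a bicyclo[3.1.0]hexane that bears the carbinyl centre on a bridgehead carbon. No ring is closed by bond formation, since the six-membered ring arises by scission of the zero-atom bridge of the bicyclo[3.1.0]hexane. The only new stereocentre, C4, is controlled by inversion at the cyclopropane carbon, so its configuration is relayed from step 7, and with the cyclopropane cis to the arylmethyl group the cis-1,3 (diequatorial) Br/CH2Ar relation (4R,6S) should result; C6 is not touched, and reversible loss of H6 should be repaired by reprotonation on the convex face. The step needs scission of C2–C4 rather than C2–C3, which is secured because capture at C4 passes through secondary and capture at C3 through primary cationic character, while capture at C1 is reversible. The tertiary cyclopropylcarbinyl alcohol should ionise far faster than the primary allylic alcohol of 15, whose allyl cation has only primary and secondary termini, and excess LiBr at low temperature should outrun hydride shift from C8 and attack of the arene on C1.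

**Step 9**
Reactants: 15 [(4R,6S)-4-bromo-6-(4-bromo-2,5-dimethoxybenzyl)-5,5-dimethylcyclohex-1-en-1-yl]methanol
Product: 18 1-bromo-4-{[(1S,3R)-3-bromo-2,2-dimethyl-6-methylidenecyclohexyl]methyl}-2,5-dimethoxybenzene, via sulfonylhydrazine 16 (not isolated), via allylic diazene 17 (not isolated)
Conditions: 2-nitrobenzenesulfonylhydrazide, PPh3, DEAD, THF, −30 °C; then 23 °C
Reagents that add atoms: none
Why: Myers reductive allylic transposition, in which Mitsunobu displacement of the primary allylic OH, loss of sulfinic acid on warming and retro-ene loss of N2 from 17 deliver H to C2 and move the alkene to the exocyclic C1=C8 position without touching C4, C6 or either C–Br bond.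

**Step 10**
Reactants: 18 1-bromo-4-{[(1S,3R)-3-bromo-2,2-dimethyl-6-methylidenecyclohexyl]methyl}-2,5-dimethoxybenzene
Product: 19 2-bromo-5-{[(1S,3R)-3-bromo-2,2-dimethyl-6-methylidenecyclohexyl]methyl}cyclohexa-2,5-diene-1,4-dione
Conditions: (NH4)2Ce(NO3)6 (2.5 equiv), MeCN/H2O, 0 °C
Reagents that add atoms: water O
Why: Oxidative demethylation of the 1,4-dimethoxyarene, which avoids the strong Lewis or Brønsted acids that would isomerise the exocyclic alkene or close a chroman.

**Step 11**
Reactants: 19 2-bromo-5-{[(1S,3R)-3-bromo-2,2-dimethyl-6-methylidenecyclohexyl]methyl}cyclohexa-2,5-diene-1,4-dione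
Product: 20 cyclocymopol
Conditions: Na2S2O4, Et2O/H2O, rt, N2
Reagents that add atoms: none
Why: Dithionite reduction of the quinone to the hydroquinone under neutral two-phase conditions that leave the alkene and both bromides untouched.

**Compound list**
1 | 2-bromo-1,4-dimethoxybenzene | COc1ccc(OC)c(Br)c1 | starting material
2 | 1-bromo-4-(bromomethyl)-2,5-dimethoxybenzene | BrCc1cc(OC)c(Br)cc1OC | intermediate
3 | 4,4-dimethylcyclopent-2-en-1-one | O=C1C=CC(C)(C)C1 | starting material
4 | (S)-1-amino-2-(methoxymethyl)pyrrolidine (SAMP) | COC[C@@H]1CCCN1N | starting material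
5 | (S)-N-(4,4-dimethylcyclopent-2-en-1-ylidene)-2-(methoxymethyl)pyrrolidin-1-amine | COC[C@@H]1CCCN1N=C1C=CC(C)(C)C1 | intermediate
6 | lithium azaenolate of 5 (5,5-dimethylcyclopenta-1,3-dienyl hydrazide) | [Li+].COC[C@@H]1CCCN1[N-]C1=CC(C)(C)C=C1 | intermediate
7 | (S)-N-[(5R)-5-(4-bromo-2,5-dimethoxybenzyl)-4,4-dimethylcyclopent-2-en-1-ylidene]-2-(methoxymethyl)pyrrolidin-1-amine | COC[C@@H]1CCCN1N=C1C=CC(C)(C)[C@H]1Cc1cc(OC)c(Br)cc1OC | intermediate
8 | (R)-5-(4-bromo-2,5-dimethoxybenzyl)-4,4-dimethylcyclopent-2-en-1-one | O=C1C=CC(C)(C)[C@H]1Cc1cc(OC)c(Br)cc1OC | intermediate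
9 | (1S,5R)-5-(4-bromo-2,5-dimethoxybenzyl)-1-{[isopropoxy(dimethyl)silyl]methyl}-4,4-dimethylcyclopent-2-en-1-ol (OH cis to arylmethyl) | O[C@@]1(C[Si](C)(C)OC(C)C)C=CC(C)(C)[C@H]1Cc1cc(OC)c(Br)cc1OC | intermediate
10 | (1S,5R)-5-(4-bromo-2,5-dimethoxybenzyl)-1-(hydroxymethyl)-4,4-dimethylcyclopent-2-en-1-ol | O[C@@]1(CO)C=CC(C)(C)[C@H]1Cc1cc(OC)c(Br)cc1OC | intermediate
11 | (1S,5R)-5-(4-bromo-2,5-dimethoxybenzyl)-4,4-dimethyl-1-{[(triethylsilyl)oxy]methyl}cyclopent-2-en-1-ol | O[C@@]1(CO[Si](CC)(CC)CC)C=CC(C)(C)[C@H]1Cc1cc(OC)c(Br)cc1OC | intermediate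
12 | (1S,2S,3R,5R)-3-(4-bromo-2,5-dimethoxybenzyl)-4,4-dimethyl-2-{[(triethylsilyl)oxy]methyl}bicyclo[3.1.0]hexan-2-ol (OH, arylmethyl and cyclopropane CH2 on one face) | O[C@@]1(CO[Si](CC)(CC)CC)[C@H]2C[C@H]2C(C)(C)[C@H]1Cc1cc(OC)c(Br)cc1OC | intermediate
13 | (1S,2S,3R,5R)-3-(4-bromo-2,5-dimethoxybenzyl)-2-(hydroxymethyl)-4,4-dimethylbicyclo[3.1.0]hexan-2-ol | O[C@@]1(CO)[C@H]2C[C@H]2C(C)(C)[C@H]1Cc1cc(OC)c(Br)cc1OC | intermediate
14 | 3-(4-bromo-2,5-dimethoxybenzyl)-2-(hydroxymethyl)-4,4-dimethylbicyclo[3.1.0]hex-2-yl cation | OC[C+]1[C@H]2C[C@H]2C(C)(C)[C@H]1Cc1cc(OC)c(Br)cc1OC | intermediate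
15 | [(4R,6S)-4-bromo-6-(4-bromo-2,5-dimethoxybenzyl)-5,5-dimethylcyclohex-1-en-1-yl]methanol | OCC1=CC[C@@H](Br)C(C)(C)[C@H]1Cc1cc(OC)c(Br)cc1OC | intermediate
16 | N-{[(4R,6S)-4-bromo-6-(4-bromo-2,5-dimethoxybenzyl)-5,5-dimethylcyclohex-1-en-1-yl]methyl}-2-nitrobenzenesulfonohydrazide | NN(CC1=CC[C@@H](Br)C(C)(C)[C@H]1Cc1cc(OC)c(Br)cc1OC)S(=O)(=O)c1ccccc1[N+](=O)[O-] | intermediate
17 | {[(4R,6S)-4-bromo-6-(4-bromo-2,5-dimethoxybenzyl)-5,5-dimethylcyclohex-1-en-1-yl]methyl}diazene | N=NCC1=CC[C@@H](Br)C(C)(C)[C@H]1Cc1cc(OC)c(Br)cc1OC | intermediate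
18 | 1-bromo-4-{[(1S,3R)-3-bromo-2,2-dimethyl-6-methylidenecyclohexyl]methyl}-2,5-dimethoxybenzene | C=C1CC[C@@H](Br)C(C)(C)[C@H]1Cc1cc(OC)c(Br)cc1OC | intermediate
19 | 2-bromo-5-{[(1S,3R)-3-bromo-2,2-dimethyl-6-methylidenecyclohexyl]methyl}cyclohexa-2,5-diene-1,4-dione | C=C1CC[C@@H](Br)C(C)(C)[C@H]1CC1=CC(=O)C(Br)=CC1=O | intermediate
20 | cyclocymopol, 2-bromo-5-{[(1S,3R)-3-bromo-2,2-dimethyl-6-methylidenecyclohexyl]methyl}benzene-1,4-diol | C=C1CC[C@@H](Br)C(C)(C)[C@H]1Cc1cc(O)c(Br)cc1O | target

Total step count: 11. Longest linear sequence: 10 steps (3 to 20, steps 2 to 11).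

**Steps most likely to fail**

**Step 8.** Several processes compete with capture at C4.
- Bromide may be captured at the apex carbon C3, because the external C2–C3 bond is the better aligned one. This keeps the five-membered ring.
- Charge build-up at neopentyl C4 may set off a methyl shift from C5.
- Hydride may shift from C8, or the arene may trap C1.

The fallback sets out from 8 and comes back at 18. It puts the C4 heteroatom in as oxygen and enlarges the ring by diazoalkane homologation. Copper-catalysed conjugate borylation of 8 (B2pin2, CuCl, Xantphos, NaOtBu, MeOH, THF) on the face anti to the arylmethyl group should give the trans β-boryl cyclopentanone F1. NaBO3·4H2O should turn it into the trans β-hydroxy ketone F2, and tBuMe2SiOTf/2,6-lutidine into the silyl ether F3. Me3SiCHN2 with AlMe3, followed by a protodesilylating work-up, should insert CH2 between C1 and the less substituted α-carbon to give the ring-enlarged cyclohexanone F4. Non-basic methylenation (Zn, CH2Br2, TiCl4) should give the methylidene silyl ether F5, and Bu4NF the axial neopentyl alcohol F6. Appel bromination (CBr4, PPh3) with inversion should then give the equatorial bromide 18.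

**Step 3.** Alkylation next to the quaternary carbon may be slow. Facial discrimination on the flat dienyl azaenolate may be poor. The stereocentre may also erode during the cleavage in step 4.

The fallback sets out from 2 and comes back at 8. It sets C6 on an open chain and closes the ring afterwards. 3,3-Dimethylpent-4-enoic acid is bound to (R)-4-benzyloxazolidin-2-one (tBuCOCl, Et3N, LiCl) to give the N-acyl oxazolidinone F7. Evans alkylation (NaN(SiMe3)2, then 2) should give the (2R)-alkylated imide F8, and LiOH/H2O2 the carboxylic acid F9. (COCl)2 followed by MeONHMe·HCl/pyridine should give the Weinreb amide F10. Vinylmagnesium bromide with an acidic quench should give the dienone F11. Ring-closing metathesis with the second-generation Hoveyda–Grubbs catalyst should then give 8.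

**Step 7.** The alkene lies between two quaternary carbons, so three things may go wrong.
- Carbenoid transfer may stall.
- Zinc halides may ionise the tertiary allylic alcohol.
- Facial control may be lost.

The fallback sets out from 8 and comes back at 13. It builds the cyclopropane before the tertiary centre. Luche reduction (NaBH4, CeCl3·7H2O, MeOH) anti to the arylmethyl group should give the cis cyclopentenol F12. Hydroxyl-directed Simmons–Smith reaction on this less crowded secondary alcohol should give the bicyclic alcohol F13, and Dess–Martin oxidation the bicyclic ketone F14. Addition of (iPrO)Me2SiCH2MgCl with LaCl3·2LiCl on the convex face should give the bicyclic β-hydroxysilane F15. Tamao oxidation (H2O2, KF, KHCO3) should give diol 13, which is then treated with HBr as in step 8.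

**Further compounds**
F1 | step 8 | 2-(4-bromo-2,5-dimethoxybenzyl)-3,3-dimethyl-4-(pinacolatoboryl)cyclopentan-1-one, boryl trans to arylmethyl | O=C1C[C@H](B2OC(C)(C)C(C)(C)O2)C(C)(C)[C@H]1Cc1cc(OC)c(Br)cc1OC
F2 | step 8 | 2-(4-bromo-2,5-dimethoxybenzyl)-4-hydroxy-3,3-dimethylcyclopentan-1-one, OH trans to arylmethyl | O=C1C[C@H](O)C(C)(C)[C@H]1Cc1cc(OC)c(Br)cc1OC
F3 | step 8 | tert-butyldimethylsilyl ether of F2 | O=C1C[C@H](O[Si](C)(C)C(C)(C)C)C(C)(C)[C@H]1Cc1cc(OC)c(Br)cc1OC
F4 | step 8 | 2-(4-bromo-2,5-dimethoxybenzyl)-4-[(tert-butyldimethylsilyl)oxy]-3,3-dimethylcyclohexan-1-one, silyloxy trans to arylmethyl | O=C1CC[C@H](O[Si](C)(C)C(C)(C)C)C(C)(C)[C@H]1Cc1cc(OC)c(Br)cc1OC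
F5 | step 8 | methylidene analogue of F4 | C=C1CC[C@H](O[Si](C)(C)C(C)(C)C)C(C)(C)[C@H]1Cc1cc(OC)c(Br)cc1OC
F6 | step 8 | 3-(4-bromo-2,5-dimethoxybenzyl)-2,2-dimethyl-4-methylidenecyclohexan-1-ol, axial OH trans to arylmethyl | C=C1CC[C@H](O)C(C)(C)[C@H]1Cc1cc(OC)c(Br)cc1OC
F7 | step 3 | (R)-4-benzyl-3-(3,3-dimethylpent-4-enoyl)oxazolidin-2-one | C=CC(C)(C)CC(=O)N1[C@H](Cc2ccccc2)COC1=O
F8 | step 3 | (R)-4-benzyl-3-[(2R)-2-(4-bromo-2,5-dimethoxybenzyl)-3,3-dimethylpent-4-enoyl]oxazolidin-2-one | C=CC(C)(C)[C@@H](Cc1cc(OC)c(Br)cc1OC)C(=O)N1[C@H](Cc2ccccc2)COC1=O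
F9 | step 3 | (R)-2-(4-bromo-2,5-dimethoxybenzyl)-3,3-dimethylpent-4-enoic acid | C=CC(C)(C)[C@@H](Cc1cc(OC)c(Br)cc1OC)C(=O)O
F10 | step 3 | (R)-2-(4-bromo-2,5-dimethoxybenzyl)-N-methoxy-N,3,3-trimethylpent-4-enamide | C=CC(C)(C)[C@@H](Cc1cc(OC)c(Br)cc1OC)C(=O)N(C)OC
F11 | step 3 | (R)-4-(4-bromo-2,5-dimethoxybenzyl)-5,5-dimethylhepta-1,6-dien-3-one | C=CC(C)(C)[C@@H](Cc1cc(OC)c(Br)cc1OC)C(=O)C=C
F12 | step 7 | (1S,5R)-5-(4-bromo-2,5-dimethoxybenzyl)-4,4-dimethylcyclopent-2-en-1-ol, OH cis to arylmethyl | O[C@H]1C=CC(C)(C)[C@H]1Cc1cc(OC)c(Br)cc1OC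
F13 | step 7 | 3-(4-bromo-2,5-dimethoxybenzyl)-4,4-dimethylbicyclo[3.1.0]hexan-2-ol, OH, arylmethyl and cyclopropane CH2 on one face | O[C@H]1[C@H]2C[C@H]2C(C)(C)[C@H]1Cc1cc(OC)c(Br)cc1OC
F14 | step 7 | 3-(4-bromo-2,5-dimethoxybenzyl)-4,4-dimethylbicyclo[3.1.0]hexan-2-one, arylmethyl cis to cyclopropane CH2 | O=C1[C@H]2C[C@H]2C(C)(C)[C@H]1Cc1cc(OC)c(Br)cc1OC
F15 | step 7 | 3-(4-bromo-2,5-dimethoxybenzyl)-2-{[isopropoxy(dimethyl)silyl]methyl}-4,4-dimethylbicyclo[3.1.0]hexan-2-ol, OH, arylmethyl and cyclopropane CH2 on one face | O[C@@]1(C[Si](C)(C)OC(C)C)[C@H]2C[C@H]2C(C)(C)[C@H]1Cc1cc(OC)c(Br)cc1OC
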